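**Strategy**

Everything rests on making ring B last, from a four-carbon diazo enone chain already attached to the stereogenic C3 of a finished (3R)-5,7-dimethoxychroman. Ring B is a contiguously 1,2,3,4-substituted benzene (C1′ chroman, C2′ OH, C3′ prenyl, C4′ OMe, C5′/C6′ H), the exact imprint of a vinylketene–ynol ether benzannulation. In one operation, light turns the (E)-α′-diazo enone into a vinylketene that takes up 1-methoxy-5-methylhex-4-en-1-yne and aromatises, forming C2′–C3′, C4′–C5′ and C1′–C2′ and releasing the C2′ phenol unprotected. C3 is set earlier by desymmetrising a prochiral diol; C8 formylation and O7 demethylation follow.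

Key step: step 9

Assumption: the sense of induction of the copper–diamine catalyst in step 4 is not predicted here; both ligand antipodes are available, and the one that delivers (R)-6 is to be chosen in a pilot run and the configuration secured by correlation.

Remark: the diazo group is introduced last, by diazo transfer to methyl enone 9, so that the base-sensitive chroman-3-carbaldehyde 7 meets only a mild amine-based olefination.

**Route**

Step 1
Reactants: 1 2-bromo-4,6-dimethoxybenzaldehyde; 2 diethyl malonate
Product: 3 diethyl 2-[(2-bromo-4,6-dimethoxyphenyl)methylidene]propanedioate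
Conditions: piperidine (0.2 equiv), AcOH (0.2 equiv), toluene, reflux, Dean–Stark
Reagents that add atoms: none
Why: Knoevenagel condensation of the activated methylene with the aldehyde, driven by azeotropic removal of water because the carbonyl group is electron-rich and flanked by two ortho substituents; no stereocentre is formed.

Step 2
Reactants: 3 diethyl 2-[(2-bromo-4,6-dimethoxyphenyl)methylidene]propanedioate
Product: 4 diethyl 2-[(2-bromo-4,6-dimethoxyphenyl)methyl]propanedioate
Conditions: NaBH4 (1.0 equiv), EtOH, 0 °C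
Reagents that add atoms: none
Why: Conjugate (1,4-) hydride reduction of the doubly activated alkylidene malonate, which at 0 °C should leave the ester groups and the aryl bromide untouched.

Step 3
Reactants: 4 diethyl 2-[(2-bromo-4,6-dimethoxyphenyl)methyl]propanedioate
Product: 5 2-[(2-bromo-4,6-dimethoxyphenyl)methyl]propane-1,3-diol
Conditions: LiAlH4 (2.5 equiv), THF, 0 °C → rt; Fieser work-up
Reagents that add atoms: none
Why: Hydride reduction of both esters gives the prochiral 2-substituted propane-1,3-diol, the aryl C–Br bond being inert to LiAlH4 at or below room temperature.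

Step 4
Reactants: 5 2-[(2-bromo-4,6-dimethoxyphenyl)methyl]propane-1,3-diol
Product: 6 [(3R)-5,7-dimethoxychroman-3-yl]methanol
Conditions: CuI (10 mol %), chiral cyclic 1,2-diamine ligand (e.g. an N,N′-dialkyl trans-cyclohexane-1,2-diamine, 20 mol %), Cs2CO3 (2 equiv), MeCN, 40 °C
Reagents that add atoms: none
Why: Copper(I)-catalysed Ullmann-type intramolecular O-arylation run as an enantioselective desymmetrisation, in which the chiral diamine–copper alkoxide differentiates the two enantiotopic CH2OH arms in the six-membered ring-forming C–O coupling and thereby creates C3, the ligand antipode being chosen to give the (R)-alcohol.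

Step 5
Reactants: 6 [(3R)-5,7-dimethoxychroman-3-yl]methanol
Product: 7 (3S)-5,7-dimethoxychroman-3-carbaldehyde
Conditions: Dess–Martin periodinane (1.2 equiv), CH2Cl2, 0 °C → rt; cold aq. Na2S2O3/NaHCO3; crude used at once
Reagents that add atoms: none
Why: Dess–Martin oxidation of the primary alcohol proceeds under near-neutral, non-enolising conditions, so the α-stereocentre (which also carries a β-aryloxy group) should neither epimerise nor eliminate; the descriptor changes from R to S only because CHO outranks C2 in the CIP order.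

Step 6
Reactants: 7 (3S)-5,7-dimethoxychroman-3-carbaldehyde; 8 dimethyl (2-oxopropyl)phosphonate
Product: 9 (3E)-4-[(3R)-5,7-dimethoxychroman-3-yl]but-3-en-2-one
Conditions: LiCl (1.2 equiv), i-Pr2NEt (1.1 equiv), MeCN, 0 °C → rt
Reagents that add atoms: none
Why: Horner–Wadsworth–Emmons olefination under Masamune–Roush conditions (lithium-chelated β-ketophosphonate deprotonated by a tertiary amine) should give the (E)-enone and is mild enough to leave the α-stereocentre of the aldehyde intact.

Step 7
Reactants: 9 (3E)-4-[(3R)-5,7-dimethoxychroman-3-yl]but-3-en-2-one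
Product: 11 (3E)-1-diazo-4-[(3R)-5,7-dimethoxychroman-3-yl]but-3-en-2-one, via trifluoroacetyl diketone 10 (not isolated)
Conditions: LiHMDS (1.1 equiv), THF, −78 °C; CF3CO2CH2CF3 (1.2 equiv), −78 °C; then p-ABSA (1.5 equiv), Et3N (1.5 equiv), H2O (1 equiv), MeCN, rt
Reagents that add atoms: 4-acetamidobenzenesulfonyl azide (p-ABSA), CC(=O)Nc1ccc(cc1)S(=O)(=O)N=[N+]=[N-]
Why: Detrifluoroacetylative diazo transfer, in which LiHMDS removes a proton kinetically from the methyl group instead of the γ-position C3, the enolate is C-trifluoroacetylated (Claisen type) to 1,3-diketone 10, and this activated methylene accepts the diazo group from the sulfonyl azide with expulsion of the trifluoroacetyl group, so that neither C3 nor the (E)-alkene is touched.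

Step 8
Reactants: 12 chloroacetaldehyde dimethyl acetal; 13 prenyl bromide (1-bromo-3-methylbut-2-ene)
Product: 15 1-methoxy-5-methylhex-4-en-1-yne, via sodium methoxyacetylide 14 (not isolated)
Conditions: NaNH2 (3.0 equiv), liq. NH3, −33 °C; then 13 (0.9 equiv), −78 → −33 °C; NH4Cl
Reagents that add atoms: none
Why: Amide-induced double elimination (loss of MeOH and HCl) with in situ deprotonation gives the acetylide, which is alkylated by SN2 attack at the primary allylic carbon of 13, and the use of exactly three equivalents of amide leaves no strong base to isomerise the skipped enyne.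

Step 9
Reactants: 11 (3E)-1-diazo-4-[(3R)-5,7-dimethoxychroman-3-yl]but-3-en-2-one; 15 1-methoxy-5-methylhex-4-en-1-yne
Product: 20 2-[(3R)-5,7-dimethoxychroman-3-yl]-5-methoxy-6-(3-methylbut-2-enyl)phenol, via vinylketene 16 (not isolated), via vinylcyclobutenone 17 (not isolated), via dienylketene 18 (not isolated), via cyclohexadienone 19 (not isolated)
Conditions: 15 (2 equiv), ClCH2CH2Cl (degassed), hν (medium-pressure Hg lamp, Pyrex, λ > 300 nm), 20 °C; then 80 °C
Reagents that add atoms: none
Why: Irradiation expels N2 and the alkenyl group shifts from the carbonyl carbon (future C2′) to the diazo carbon (future C5′) in a photochemical Wolff rearrangement, giving (E)-vinylketene 16; its electrophilic ketene carbon is attacked by the prenyl-bearing β-carbon of the ynol ether, and the regiodefined [2+2] adduct 17 (C2′–C3′ and C4′–C5′ made) opens by thermal 4π electrocyclic cleavage to dienylketene 18 with the ketenyl and vinyl groups cis. Ring B then closes by a thermal disrotatory 6π electrocyclisation that joins the ketene carbon C2′ to C1′, and dienone 19 enolises to the aromatic phenol. This is the known Danheiser benzannulation of α,β-unsaturated α′-diazo ketones with alkoxyalkynes, which delivers 3-alkoxyphenols (resorcinol monoethers). No stereocentre is created; C3 is a spectator that should keep its configuration because the medium is neutral and the (E)-geometry of the alkene rules out a 1,5-hydrogen shift from C3 to the ketene. The selectivity needed is the regiochemistry of the [2+2] step, which the polarisation of the partners secures (the oxygen-bearing alkyne carbon bonds to the ketene α-carbon), placing OMe at C4′, prenyl at C3′ and the free OH at C2′; the ynol ether is a far better ketenophile than the trisubstituted prenyl alkene, and a methyl ynol ether cannot be lost by retro-ene fragmentation on heating.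

Step 10
Reactants: 20 2-[(3R)-5,7-dimethoxychroman-3-yl]-5-methoxy-6-(3-methylbut-2-enyl)phenol
Product: 21 2-[(3R)-5,7-dimethoxychroman-3-yl]-5-methoxy-6-(3-methylbut-2-enyl)phenyl acetate
Conditions: Ac2O (1.5 equiv), pyridine, DMAP (0.1 equiv), CH2Cl2, rt
Reagents that add atoms: acetic anhydride, CC(=O)OC(C)=O
Why: DMAP-catalysed O-acylation of the hindered C2′ phenol masks the acidic OH and lowers the nucleophilicity of ring B before the electrophilic formylation.

Step 11
Reactants: 21 2-[(3R)-5,7-dimethoxychroman-3-yl]-5-methoxy-6-(3-methylbut-2-enyl)phenyl acetate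
Product: 23 2-[(3R)-8-formyl-5,7-dimethoxychroman-3-yl]-5-methoxy-6-(3-methylbut-2-enyl)phenyl acetate, via C8 iminium salt 22 (not isolated)
Conditions: POCl3 (1.5 equiv), DMF, 0 °C → rt; then aq. NaOAc, rt
Reagents that add atoms: N,N-dimethylformamide, CN(C)C=O; water, O
Why: Vilsmeier–Haack formylation, in which the chloroiminium ion should attack only the 1,3,5-trioxygenated ring A and there at C8, which lies between the ring oxygen O1 and one methoxy group and is less hindered than C6 between two methoxy groups (the usual C8 preference of 5,7-dialkoxychromans), while the acetylated ring B and the prenyl alkene are too weakly nucleophilic to compete; hydrolysis of 22 gives the aldehyde.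

Step 12
Reactants: 23 2-[(3R)-8-formyl-5,7-dimethoxychroman-3-yl]-5-methoxy-6-(3-methylbut-2-enyl)phenyl acetate
Product: 24 2-[(3R)-8-formyl-7-hydroxy-5-methoxychroman-3-yl]-5-methoxy-6-(3-methylbut-2-enyl)phenyl acetate
Conditions: MgI2 (3 equiv), Et2O–toluene, 60 °C; aq. NH4Cl
Reagents that add atoms: none
Why: Chelation-controlled aryl methyl ether cleavage, in which Mg(II) bridges the C8 formyl oxygen and O7 and iodide removes the O7 methyl group by SN2 attack, whereas the 5- and 4′-methoxy groups cannot chelate and the ring O1–C2 bond is a far poorer SN2 site; the acetate keeps acidic OH out of the medium so the prenyl group is not exposed to HI.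

Step 13
Reactants: 24 2-[(3R)-8-formyl-7-hydroxy-5-methoxychroman-3-yl]-5-methoxy-6-(3-methylbut-2-enyl)phenyl acetate
Product: 25 (3R)-7-hydroxy-3-[2-hydroxy-4-methoxy-3-(3-methylbut-2-enyl)phenyl]-5-methoxychroman-8-carbaldehyde
Conditions: K2CO3 (2 equiv), MeOH, 0 °C → rt; aq. NH4Cl
Reagents that add atoms: none
Why: Base-mediated methanolysis (transesterification) of the aryl acetate releases the C2′ phenol under conditions to which the non-enolisable aldehyde, the prenyl group and the non-acidic C3–H are inert.

**Compound list**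

1 | 2-bromo-4,6-dimethoxybenzaldehyde | COc1cc(Br)c(C=O)c(OC)c1 | starting material
2 | diethyl malonate | CCOC(=O)CC(=O)OCC | starting material
3 | diethyl 2-[(2-bromo-4,6-dimethoxyphenyl)methylidene]propanedioate | CCOC(=O)C(=Cc1c(Br)cc(OC)cc1OC)C(=O)OCC | intermediate
4 | diethyl 2-[(2-bromo-4,6-dimethoxyphenyl)methyl]propanedioate | CCOC(=O)C(Cc1c(Br)cc(OC)cc1OC)C(=O)OCC | intermediate
5 | 2-[(2-bromo-4,6-dimethoxyphenyl)methyl]propane-1,3-diol | OCC(CO)Cc1c(Br)cc(OC)cc1OC | intermediate
6 | [(3R)-5,7-dimethoxychroman-3-yl]methanol | OC[C@@H]1COc2cc(OC)cc(OC)c2C1 | intermediate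
7 | (3S)-5,7-dimethoxychroman-3-carbaldehyde | O=C[C@@H]1COc2cc(OC)cc(OC)c2C1 | intermediate
8 | dimethyl (2-oxopropyl)phosphonate | COP(=O)(CC(C)=O)OC | starting material
9 | (3E)-4-[(3R)-5,7-dimethoxychroman-3-yl]but-3-en-2-one | CC(=O)/C=C/[C@@H]1COc2cc(OC)cc(OC)c2C1 | intermediate
10 | (5E)-6-[(3R)-5,7-dimethoxychroman-3-yl]-1,1,1-trifluorohex-5-ene-2,4-dione (present as its lithium enolate) | FC(F)(F)C(=O)CC(=O)/C=C/[C@@H]1COc2cc(OC)cc(OC)c2C1 | intermediate (not isolated)
11 | (3E)-1-diazo-4-[(3R)-5,7-dimethoxychroman-3-yl]but-3-en-2-one | [N-]=[N+]=CC(=O)/C=C/[C@@H]1COc2cc(OC)cc(OC)c2C1 | intermediate (key-step precursor)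
12 | chloroacetaldehyde dimethyl acetal (2-chloro-1,1-dimethoxyethane) | COC(CCl)OC | starting material
13 | prenyl bromide (1-bromo-3-methylbut-2-ene) | CC(C)=CCBr | starting material
14 | sodium methoxyacetylide | [Na+].[C-]#COC | intermediate (not isolated)
15 | 1-methoxy-5-methylhex-4-en-1-yne | COC#CCC=C(C)C | intermediate
16 | (3E)-4-[(3R)-5,7-dimethoxychroman-3-yl]buta-1,3-dien-1-one | O=C=C/C=C/[C@@H]1COc2cc(OC)cc(OC)c2C1 | intermediate (not isolated)
17 | 4-{(E)-2-[(3R)-5,7-dimethoxychroman-3-yl]ethenyl}-3-methoxy-2-(3-methylbut-2-enyl)cyclobut-2-en-1-one (either epimer at ring C4) | O=C1C(CC=C(C)C)=C(OC)C1/C=C/[C@@H]2COc3cc(OC)cc(OC)c3C2 | intermediate (not isolated)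
18 | (3E,5E)-6-[(3R)-5,7-dimethoxychroman-3-yl]-3-methoxy-2-(3-methylbut-2-enyl)hexa-1,3,5-trien-1-one | O=C=C(CC=C(C)C)/C(OC)=C\C=C\[C@@H]1COc2cc(OC)cc(OC)c2C1 | intermediate (not isolated)
19 | 6-[(3R)-5,7-dimethoxychroman-3-yl]-3-methoxy-2-(3-methylbut-2-enyl)cyclohexa-2,4-dien-1-one (either epimer at ring C6) | O=C1C(CC=C(C)C)=C(OC)C=CC1[C@@H]2COc3cc(OC)cc(OC)c3C2 | intermediate (not isolated)
20 | 2-[(3R)-5,7-dimethoxychroman-3-yl]-5-methoxy-6-(3-methylbut-2-enyl)phenol | COc1ccc([C@@H]2COc3cc(OC)cc(OC)c3C2)c(O)c1CC=C(C)C | intermediate (key-step product)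
21 | 2-[(3R)-5,7-dimethoxychroman-3-yl]-5-methoxy-6-(3-methylbut-2-enyl)phenyl acetate | COc1ccc([C@@H]2COc3cc(OC)cc(OC)c3C2)c(OC(C)=O)c1CC=C(C)C | intermediate
22 | N-{[(3R)-3-[2-acetoxy-4-methoxy-3-(3-methylbut-2-enyl)phenyl]-5,7-dimethoxychroman-8-yl]methylidene}-N-methylmethanaminium dichlorophosphate | COc1ccc([C@@H]2COc3c(C=[N+](C)C)c(OC)cc(OC)c3C2)c(OC(C)=O)c1CC=C(C)C.[O-]P(=O)(Cl)Cl | intermediate (not isolated)
23 | 2-[(3R)-8-formyl-5,7-dimethoxychroman-3-yl]-5-methoxy-6-(3-methylbut-2-enyl)phenyl acetate | COc1ccc([C@@H]2COc3c(C=O)c(OC)cc(OC)c3C2)c(OC(C)=O)c1CC=C(C)C | intermediate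
24 | 2-[(3R)-8-formyl-7-hydroxy-5-methoxychroman-3-yl]-5-methoxy-6-(3-methylbut-2-enyl)phenyl acetate | COc1ccc([C@@H]2COc3c(C=O)c(O)cc(OC)c3C2)c(OC(C)=O)c1CC=C(C)C | intermediate
25 | (3R)-7-hydroxy-3-[2-hydroxy-4-methoxy-3-(3-methylbut-2-enyl)phenyl]-5-methoxychroman-8-carbaldehyde | COc1ccc([C@@H]2COc3c(C=O)c(O)cc(OC)c3C2)c(O)c1CC=C(C)C | target

**Step count and risks**

Total: 13 steps. Longest linear sequence: 12 steps (steps 1–7 and 9–13); step 8 is a one-step side branch.

Steps most likely to fail:

1. Step 9 (key step). Capture of the photogenerated vinylketene by the ynol ether may lose out to ketene dimerisation, to acylation of the freshly formed C2′ phenol by a second ketene, or to light- and heat-induced decay of the skipped enyne ether, so that ring B is not assembled efficiently. The fallback gives up the annulation: ring B is brought in as a finished arene, C3 is set by an oxazolidinone auxiliary and the pyran ring is closed last. It sets out from 1 and 13 and comes back at 20. Commercial 1-methoxy-3-(methoxymethoxy)benzene is lithiated between its two oxygens (n-BuLi, THF, 0 °C), transmetallated (CuBr·SMe2) and alkylated with 13 to give 1-methoxy-3-(methoxymethoxy)-2-(3-methylbut-2-enyl)benzene F1. A second lithiation ortho to the MOM ether and opening of ethylene oxide (BF3·OEt2, −78 °C) would give arylethanol F2, which is oxidised (TEMPO, PhI(OAc)2, MeCN/H2O) to arylacetic acid F3 and coupled (PivCl, Et3N; then lithiated (R)-4-benzyloxazolidin-2-one) to N-acyl oxazolidinone F4. In parallel, 1 is reduced (NaBH4, MeOH) to benzyl alcohol F5 and converted (PBr3, Et2O, 0 °C) to benzyl bromide F6. Evans alkylation of the sodium enolate of F4 (NaHMDS, THF, −78 °C) with F6 should give the (2R)-alkylated imide F7, the electrophile entering anti to the auxiliary benzyl group. Reductive removal of the auxiliary (LiBH4, Et2O/MeOH, 0 °C) gives primary alcohol F8, intramolecular Ullmann etherification (CuI, 1,10-phenanthroline, Cs2CO3, toluene, 100 °C) gives MOM-protected isoflavan F9, and mild MOM cleavage (ZnBr2, n-PrSH, CH2Cl2, 0 °C) gives 20.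

2. Step 4. The catalyst may discriminate poorly between the two enantiotopic hydroxymethyl arms of a tertiary prochiral carbon, or oxidative addition of the aryl bromide may be too slow at the low temperature that selectivity demands. The fallback separates the enantio-determining event from the ring closure and runs from 5 back to 6. Lipase-catalysed monoacetylation of 5 (Pseudomonas cepacia lipase, vinyl acetate, i-Pr2O, rt; enzymatic hydrolysis of the diacetate serves if the opposite sense is obtained) would give (R)-monoacetate F10. The free arm is tritylated (TrCl, pyridine, DMAP) to trityl ether acetate F11, and the acetate is removed (K2CO3, MeOH) to give mono-trityl ether F12, in which no acyl or silyl migration can scramble the centre. Achiral Ullmann cyclisation (CuI, 1,10-phenanthroline, Cs2CO3, toluene, 100 °C) gives chroman trityl ether F13, and detritylation (TsOH·H2O cat., MeOH/CH2Cl2, rt) returns 6.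

3. Step 11. The chloroiminium ion may attack C6 in competition with C8, or the acidic, electrophilic medium may damage the prenyl double bond. The fallback replaces electrophilic formylation by halogenation and palladium-catalysed reductive carbonylation, from 21 to 23. NBS (1.0 equiv, CH2Cl2, −78 °C) should brominate ring A at C8, the position at which 5,7-dialkoxyflavans are known to brominate, under non-acidic conditions, giving C8 bromide F14, from which any C6 isomer is separated. Formylation with CO/H2 (Pd(OAc)2, di(1-adamantyl)-n-butylphosphine, TMEDA, toluene, 100 °C) then gives 23.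

**Further compounds**

F1 | step 9 | 1-methoxy-3-(methoxymethoxy)-2-(3-methylbut-2-enyl)benzene | COCOc1cccc(OC)c1CC=C(C)C
F2 | step 9 | 2-[4-methoxy-2-(methoxymethoxy)-3-(3-methylbut-2-enyl)phenyl]ethanol | OCCc1ccc(OC)c(CC=C(C)C)c1OCOC
F3 | step 9 | [4-methoxy-2-(methoxymethoxy)-3-(3-methylbut-2-enyl)phenyl]acetic acid | OC(=O)Cc1ccc(OC)c(CC=C(C)C)c1OCOC
F4 | step 9 | (4R)-4-benzyl-3-{[4-methoxy-2-(methoxymethoxy)-3-(3-methylbut-2-enyl)phenyl]acetyl}oxazolidin-2-one | O=C(Cc1ccc(OC)c(CC=C(C)C)c1OCOC)N1[C@H](Cc2ccccc2)COC1=O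
F5 | step 9 | (2-bromo-4,6-dimethoxyphenyl)methanol | OCc1c(Br)cc(OC)cc1OC
F6 | step 9 | 1-bromo-2-(bromomethyl)-3,5-dimethoxybenzene | BrCc1c(Br)cc(OC)cc1OC
F7 | step 9 | (4R)-4-benzyl-3-{(2R)-3-(2-bromo-4,6-dimethoxyphenyl)-2-[4-methoxy-2-(methoxymethoxy)-3-(3-methylbut-2-enyl)phenyl]propanoyl}oxazolidin-2-one | O=C([C@H](Cc1c(Br)cc(OC)cc1OC)c1ccc(OC)c(CC=C(C)C)c1OCOC)N1[C@H](Cc2ccccc2)COC1=O
F8 | step 9 | (2R)-3-(2-bromo-4,6-dimethoxyphenyl)-2-[4-methoxy-2-(methoxymethoxy)-3-(3-methylbut-2-enyl)phenyl]propan-1-ol | OC[C@H](Cc1c(Br)cc(OC)cc1OC)c1ccc(OC)c(CC=C(C)C)c1OCOC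
F9 | step 9 | (3R)-5,7-dimethoxy-3-[4-methoxy-2-(methoxymethoxy)-3-(3-methylbut-2-enyl)phenyl]chroman | COCOc1c([C@@H]2COc3cc(OC)cc(OC)c3C2)ccc(OC)c1CC=C(C)C
F10 | step 4 | (2R)-2-[(2-bromo-4,6-dimethoxyphenyl)methyl]-3-hydroxypropyl acetate | OC[C@H](COC(C)=O)Cc1c(Br)cc(OC)cc1OC
F11 | step 4 | (2R)-2-[(2-bromo-4,6-dimethoxyphenyl)methyl]-3-(trityloxy)propyl acetate | C(c1ccccc1)(c1ccccc1)(c1ccccc1)OC[C@H](COC(C)=O)Cc1c(Br)cc(OC)cc1OC
F12 | step 4 | (2S)-2-[(2-bromo-4,6-dimethoxyphenyl)methyl]-3-(trityloxy)propan-1-ol | C(c1ccccc1)(c1ccccc1)(c1ccccc1)OC[C@H](CO)Cc1c(Br)cc(OC)cc1OC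
F13 | step 4 | (3S)-5,7-dimethoxy-3-[(trityloxy)methyl]chroman | C(c1ccccc1)(c1ccccc1)(c1ccccc1)OC[C@@H]1COc2cc(OC)cc(OC)c2C1
F14 | step 11 | 2-[(3R)-8-bromo-5,7-dimethoxychroman-3-yl]-5-methoxy-6-(3-methylbut-2-enyl)phenyl acetate | COc1ccc([C@@H]2COc3c(Br)c(OC)cc(OC)c3C2)c(OC(C)=O)c1CC=C(C)C
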